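## Retrosynthetic overview

1. The target γ-lactone (acyl C2–O1 bond, last ring formed) comes from hydroxy acid 11, made by chemoselective hydride reduction of the C5 lactone carbonyl of lactone acid 10; the ring oxygen of 10 becomes the free C7' hydroxyl.
2. Key disconnection: the C7'–O bond of 10 (first ring formed) comes from 5-exo addition of the C5 carboxyl to a p-quinone methide, generated by benzylic C–H oxidation of the C2-symmetric diacid 8; this sets C7'.
3. 8 comes from the C3–C4 bond, made by auxiliary-controlled oxidative enolate homocoupling of imide 4 (sets C3 and C4), then hydrolysis.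
4. 4 comes from dihydroferulic acid 1 and oxazolidinone 2.

Atom labels follow the target lactone: C2 carbonyl, C3 (α), C4 (β), C5 (OCH2), C7' the carbinol carbon on C3, C7 the benzylic CH2 on C4; the target is read as (3S,4R,7'S).

## Route

Step 1
Reactants: 1 3-(4-hydroxy-3-methoxyphenyl)propanoic acid; 2 (4S)-4-isopropyloxazolidin-2-one
Product: 4 2-methoxy-4-{3-oxo-3-[(4S)-2-oxo-4-isopropyloxazolidin-3-yl]propyl}phenyl pivalate, via mixed pivalic anhydride 3 (not isolated)
Conditions: PivCl (2.2 equiv), Et3N, DMAP (cat.), THF, −20 to 0 °C (acid added to the acyl chloride); then 2, LiCl, rt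
Reagents that add atoms: pivaloyl chloride, CC(C)(C)C(=O)Cl
Why: The acyl chloride caps the phenol and activates the acid as a mixed anhydride in one pot, and LiCl-assisted N-acylation of the oxazolidinone (mixed-anhydride imide formation) then takes the less hindered carbonyl; no stereocentre is formed.

Step 2
Reactants: 4 2-methoxy-4-{3-oxo-3-[(4S)-2-oxo-4-isopropyloxazolidin-3-yl]propyl}phenyl pivalate (two molecules)
Product: 6 (2R,3R)-2,3-bis[3-methoxy-4-(pivaloyloxy)benzyl]-1,4-bis[(4S)-2-oxo-4-isopropyloxazolidin-3-yl]butane-1,4-dione, via lithium Z-enolate 5 (not isolated)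
Conditions: LiN(iPr)2 (LDA, 1.1 equiv), THF, −78 °C; then TiCl4 (1.1 equiv), −78 °C to rt
Reagents that add atoms: none
Why: Oxidative enolate homocoupling of an N-acyl oxazolidinone: tetravalent titanium oxidises the chelated Z-enolate by one electron (going to trivalent titanium) and the two α-carbons join on the face away from the isopropyl group of each half, as in auxiliary-controlled alkylation, which sets both new centres R (C3 and C4 of the target).

Step 3
Reactants: 6 (2R,3R)-2,3-bis[3-methoxy-4-(pivaloyloxy)benzyl]-1,4-bis[(4S)-2-oxo-4-isopropyloxazolidin-3-yl]butane-1,4-dione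
Product: 8 (2R,3R)-2,3-bis(4-hydroxy-3-methoxybenzyl)butanedioic acid, via diperoxy acid 7 (not isolated)
Conditions: LiOH, H2O2, THF–H2O, 0 °C to rt; then Na2SO3; then HCl
Reagents that add atoms: hydrogen peroxide, OO
Why: Hydroperoxide cleavage of both N-acyl oxazolidinones (exocyclic attack, no epimerisation of the α-centres) also perhydrolyses both aryl pivalates, and sulfite reduces the peroxy acids; no stereocentre is touched and 2 is recovered.

Step 4
Reactants: 8 (2R,3R)-2,3-bis(4-hydroxy-3-methoxybenzyl)butanedioic acid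
Product: 10 (2S,3S,4R)-4-(4-hydroxy-3-methoxybenzyl)-2-(4-hydroxy-3-methoxyphenyl)-5-oxotetrahydrofuran-3-carboxylic acid, via quinone methide 9 (not isolated)
Conditions: DDQ (0.6 equiv), 1,4-dioxane, 10 °C to rt
Reagents that add atoms: none
Why: Proposed new method: desymmetrising benzylic C–H lactonisation of a C2-symmetric 2,3-bis(4-hydroxybenzyl)succinic acid; DDQ removes a hydride (or H atom then electron) from the phenol-activated benzylic CH2 of one guaiacyl arm to give p-quinone methide 9, whose electrophilic C7' lies five atoms from the C5 carboxyl (the C2 carboxyl could only give a β-lactone), so 5-exo 1,6-addition with rearomatisation forms the C7'–O bond; C3 and C4 are fixed and their ring substituents (CO2H, benzyl) end up cis, so the aryl group goes to the opposite face, trans to both, which is (7'S), and reversible ionisation of the p-hydroxybenzylic C–O bond would lead to the same isomer; the second arm is equally reactive, so the oxidant is kept sub-stoichiometric (statistical estimate about 40% of 10 at half conversion, unreacted 8 recovered by base extraction and recycled); closest known reaction types are DDQ or Ag2O oxidation of 4-alkylphenols to p-quinone methides, carboxyl trapping of quinone methides in the oxidative 8–8 dimerisation of ferulic and sinapic acids to bis-lactones, and DDQ-mediated benzylic oxidative lactonisation of electron-rich arylalkanoic acids.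

Step 5
Reactants: 10 (2S,3S,4R)-4-(4-hydroxy-3-methoxybenzyl)-2-(4-hydroxy-3-methoxyphenyl)-5-oxotetrahydrofuran-3-carboxylic acid
Product: 12 (3S,4R)-4-(4-hydroxy-3-methoxybenzyl)-3-[(S)-hydroxy(4-hydroxy-3-methoxyphenyl)methyl]dihydrofuran-2(3H)-one, via hydroxy acid 11 (not isolated)
Conditions: LiBH4 (5 equiv), THF, 0 °C to rt; then 1 M HCl to pH 2–3, 0 °C to rt
Reagents that add atoms: none
Why: Chemoselective ester reduction followed by lactonisation: LiBH4 reduces the C5 lactone carbonyl to the primary alcohol and frees the C7' hydroxyl while the lithium carboxylate at C2 is inert, and on mild acidification the γ-hydroxy acid closes the new γ-lactone (the benzylic hydroxyl could only give a β-lactone); no stereocentre is touched.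

## Compound list

1 | 3-(4-hydroxy-3-methoxyphenyl)propanoic acid (dihydroferulic acid) | COc1cc(CCC(=O)O)ccc1O | starting material
2 | (4S)-4-isopropyloxazolidin-2-one | CC(C)[C@H]1COC(=O)N1 | starting material
3 | 3-[3-methoxy-4-(pivaloyloxy)phenyl]propanoic pivalic anhydride | COc1cc(CCC(=O)OC(=O)C(C)(C)C)ccc1OC(=O)C(C)(C)C | intermediate (not isolated)
4 | 2-methoxy-4-{3-oxo-3-[(4S)-2-oxo-4-isopropyloxazolidin-3-yl]propyl}phenyl pivalate | COc1cc(CCC(=O)N2[C@@H](C(C)C)COC2=O)ccc1OC(=O)C(C)(C)C | intermediate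
5 | lithium (Z)-1-[(4S)-2-oxo-4-isopropyloxazolidin-3-yl]-3-[3-methoxy-4-(pivaloyloxy)phenyl]prop-1-en-1-olate | COc1cc(C/C=C(\[O-])N2[C@@H](C(C)C)COC2=O)ccc1OC(=O)C(C)(C)C.[Li+] | intermediate (not isolated)
6 | (2R,3R)-2,3-bis[3-methoxy-4-(pivaloyloxy)benzyl]-1,4-bis[(4S)-2-oxo-4-isopropyloxazolidin-3-yl]butane-1,4-dione | CC(C)[C@H]1COC(=O)N1C(=O)[C@H](Cc1ccc(OC(=O)C(C)(C)C)c(OC)c1)[C@@H](Cc1ccc(OC(=O)C(C)(C)C)c(OC)c1)C(=O)N1[C@@H](C(C)C)COC1=O | intermediate
7 | (2R,3R)-2,3-bis(4-hydroxy-3-methoxybenzyl)butanediperoxoic acid | OOC(=O)[C@H](Cc1ccc(O)c(OC)c1)[C@@H](Cc1ccc(O)c(OC)c1)C(=O)OO | intermediate (not isolated)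
8 | (2R,3R)-2,3-bis(4-hydroxy-3-methoxybenzyl)butanedioic acid | OC(=O)[C@H](Cc1ccc(O)c(OC)c1)[C@@H](Cc1ccc(O)c(OC)c1)C(=O)O | intermediate
9 | (2R,3R)-2-(4-hydroxy-3-methoxybenzyl)-3-[(3-methoxy-4-oxocyclohexa-2,5-dien-1-ylidene)methyl]butanedioic acid (exocyclic C=C geometry not defined) | OC(=O)[C@H](Cc1ccc(O)c(OC)c1)[C@H](C(O)=O)C=C1C=CC(=O)C(OC)=C1 | intermediate (not isolated)
10 | (2S,3S,4R)-4-(4-hydroxy-3-methoxybenzyl)-2-(4-hydroxy-3-methoxyphenyl)-5-oxotetrahydrofuran-3-carboxylic acid | O=C1O[C@H](c2ccc(O)c(OC)c2)[C@@H](C(O)=O)[C@H]1Cc1ccc(O)c(OC)c1 | intermediate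
11 | (2S,3R)-2-[(S)-hydroxy(4-hydroxy-3-methoxyphenyl)methyl]-3-(hydroxymethyl)-4-(4-hydroxy-3-methoxyphenyl)butanoic acid | COc1cc(C[C@@H](CO)[C@H](C(=O)O)[C@H](O)c2ccc(O)c(OC)c2)ccc1O | intermediate (not isolated)
12 | (3S,4R)-4-(4-hydroxy-3-methoxybenzyl)-3-[(S)-hydroxy(4-hydroxy-3-methoxyphenyl)methyl]dihydrofuran-2(3H)-one | COc1cc(C[C@H]2COC(=O)[C@@H]2[C@H](O)c2ccc(O)c(OC)c2)ccc1O | target

## Step count and risks

Total step count: 5. Longest linear sequence: 5 steps (1 → 4 → 6 → 8 → 10 → 12).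

The three steps most likely to fail:

**Step 4 (the proposed new step).** The quinone methide may tautomerise to the arylidene succinic acid, cyclise onto the other arene, or be oxidised a second time to the bis-lactone before a useful amount of 10 builds up. The fallback uses known chemistry only, sets out from 4 and comes back at 12, and builds C7' by the classical lactone aldol.
- The sodium enolate of 4 (NaN(SiMe3)2, THF, −78 °C) is alkylated with tert-butyl bromoacetate, on the face away from the isopropyl group, to give tert-butyl (3R)-4-[(4S)-2-oxo-4-isopropyloxazolidin-3-yl]-3-[3-methoxy-4-(pivaloyloxy)benzyl]-4-oxobutanoate F1.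
- LiBH4 (THF with a little MeOH, 0 °C) removes the auxiliary reductively and cleaves the pivalate, giving tert-butyl (3R)-3-(hydroxymethyl)-4-(4-hydroxy-3-methoxyphenyl)butanoate F2.
- TsOH (cat.) in warm toluene closes (R)-4-(4-hydroxy-3-methoxybenzyl)dihydrofuran-2(3H)-one F3.
- The phenoxide–enolate dianion of F3 (LiN(iPr)2, 2.2 equiv, THF, −78 °C) adds to commercial 4-[(tert-butyldimethylsilyl)oxy]-3-methoxybenzaldehyde anti to the benzyl group. This gives the trans-lactone as both C7' epimers in roughly equal amounts.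
- The (7'S)-epimer, (3S,4R)-3-[(S)-{4-[(tert-butyldimethylsilyl)oxy]-3-methoxyphenyl}(hydroxy)methyl]-4-(4-hydroxy-3-methoxybenzyl)dihydrofuran-2(3H)-one F4, is separated by chromatography and desilylated (Bu4NF buffered with AcOH, THF, 0 °C) to 12.

**Step 5.** With free phenols under basic hydride, the aryloxyborate may expel the benzylic carboxylate from 10 to give a quinone methide, which hydride would reduce back to 8. The fallback sets out from 10 and comes back at 12, and masks the phenols first.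
- TBSCl and imidazole in DMF silylate both phenols and the carboxyl group, giving tert-butyldimethylsilyl (2S,3S,4R)-4-{4-[(tert-butyldimethylsilyl)oxy]-3-methoxybenzyl}-2-{4-[(tert-butyldimethylsilyl)oxy]-3-methoxyphenyl}-5-oxotetrahydrofuran-3-carboxylate F5.
- Brief treatment with AcOH–H2O–THF hydrolyses only the silyl ester, giving (2S,3S,4R)-4-{4-[(tert-butyldimethylsilyl)oxy]-3-methoxybenzyl}-2-{4-[(tert-butyldimethylsilyl)oxy]-3-methoxyphenyl}-5-oxotetrahydrofuran-3-carboxylic acid F6.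
- LiBH4 in THF reduces the lactone, now without any phenoxide, to (2S,3R)-4-{4-[(tert-butyldimethylsilyl)oxy]-3-methoxyphenyl}-2-[(S)-{4-[(tert-butyldimethylsilyl)oxy]-3-methoxyphenyl}(hydroxy)methyl]-3-(hydroxymethyl)butanoic acid F7.
- Mild acidification closes (3S,4R)-4-{4-[(tert-butyldimethylsilyl)oxy]-3-methoxybenzyl}-3-[(S)-{4-[(tert-butyldimethylsilyl)oxy]-3-methoxyphenyl}(hydroxy)methyl]dihydrofuran-2(3H)-one F8.
- Bu4NF buffered with AcOH (THF, 0 °C) removes both silyl ethers to give 12.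

**Step 2.** The homocoupling may give low yield or poor diastereoselectivity with the aryl pivalates present. The fallback sets out from 1 and comes back at 8, and replaces auxiliary control by an achiral coupling and a resolution.
- O-Benzylation of 1 (BnCl, NaOH, aqueous EtOH, reflux) gives 3-[4-(benzyloxy)-3-methoxyphenyl]propanoic acid F9.
- Its dianion (LiN(iPr)2, 2.2 equiv, THF, 0 °C) is coupled with I2 (0.5 equiv, −78 °C to rt). After removal of the meso isomer by crystallisation this gives racemic (2R*,3R*)-2,3-bis[4-(benzyloxy)-3-methoxybenzyl]butanedioic acid F10.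
- Classical resolution through a diastereomeric salt with a chiral amine (cinchonidine as first choice) gives (2R,3R)-2,3-bis[4-(benzyloxy)-3-methoxybenzyl]butanedioic acid F11.
- Hydrogenolysis (H2, Pd/C, EtOAc–EtOH) gives 8.

## Further compounds

F1 | step 4 | tert-butyl (3R)-4-[(4S)-2-oxo-4-isopropyloxazolidin-3-yl]-3-[3-methoxy-4-(pivaloyloxy)benzyl]-4-oxobutanoate | CC(C)[C@H]1COC(=O)N1C(=O)[C@H](Cc1ccc(OC(=O)C(C)(C)C)c(OC)c1)CC(=O)OC(C)(C)C
F2 | step 4 | tert-butyl (3R)-3-(hydroxymethyl)-4-(4-hydroxy-3-methoxyphenyl)butanoate | OC[C@H](Cc1ccc(O)c(OC)c1)CC(=O)OC(C)(C)C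
F3 | step 4 | (R)-4-(4-hydroxy-3-methoxybenzyl)dihydrofuran-2(3H)-one | COc1cc(C[C@H]2COC(=O)C2)ccc1O
F4 | step 4 | (3S,4R)-3-[(S)-{4-[(tert-butyldimethylsilyl)oxy]-3-methoxyphenyl}(hydroxy)methyl]-4-(4-hydroxy-3-methoxybenzyl)dihydrofuran-2(3H)-one | COc1cc(C[C@H]2COC(=O)[C@@H]2[C@H](O)c2ccc(O[Si](C)(C)C(C)(C)C)c(OC)c2)ccc1O
F5 | step 5 | tert-butyldimethylsilyl (2S,3S,4R)-4-{4-[(tert-butyldimethylsilyl)oxy]-3-methoxybenzyl}-2-{4-[(tert-butyldimethylsilyl)oxy]-3-methoxyphenyl}-5-oxotetrahydrofuran-3-carboxylate | O=C1O[C@H](c2ccc(O[Si](C)(C)C(C)(C)C)c(OC)c2)[C@@H](C(=O)O[Si](C)(C)C(C)(C)C)[C@H]1Cc1ccc(O[Si](C)(C)C(C)(C)C)c(OC)c1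
F6 | step 5 | (2S,3S,4R)-4-{4-[(tert-butyldimethylsilyl)oxy]-3-methoxybenzyl}-2-{4-[(tert-butyldimethylsilyl)oxy]-3-methoxyphenyl}-5-oxotetrahydrofuran-3-carboxylic acid | O=C1O[C@H](c2ccc(O[Si](C)(C)C(C)(C)C)c(OC)c2)[C@@H](C(O)=O)[C@H]1Cc1ccc(O[Si](C)(C)C(C)(C)C)c(OC)c1
F7 | step 5 | (2S,3R)-4-{4-[(tert-butyldimethylsilyl)oxy]-3-methoxyphenyl}-2-[(S)-{4-[(tert-butyldimethylsilyl)oxy]-3-methoxyphenyl}(hydroxy)methyl]-3-(hydroxymethyl)butanoic acid | COc1cc(C[C@@H](CO)[C@H](C(=O)O)[C@H](O)c2ccc(O[Si](C)(C)C(C)(C)C)c(OC)c2)ccc1O[Si](C)(C)C(C)(C)C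
F8 | step 5 | (3S,4R)-4-{4-[(tert-butyldimethylsilyl)oxy]-3-methoxybenzyl}-3-[(S)-{4-[(tert-butyldimethylsilyl)oxy]-3-methoxyphenyl}(hydroxy)methyl]dihydrofuran-2(3H)-one | COc1cc(C[C@H]2COC(=O)[C@@H]2[C@H](O)c2ccc(O[Si](C)(C)C(C)(C)C)c(OC)c2)ccc1O[Si](C)(C)C(C)(C)C
F9 | step 2 | 3-[4-(benzyloxy)-3-methoxyphenyl]propanoic acid | COc1cc(CCC(=O)O)ccc1OCc1ccccc1
F10 | step 2 | racemic (2R*,3R*)-2,3-bis[4-(benzyloxy)-3-methoxybenzyl]butanedioic acid (both enantiomers) | OC(=O)[C@H](Cc1ccc(OCc2ccccc2)c(OC)c1)[C@@H](Cc1ccc(OCc2ccccc2)c(OC)c1)C(=O)O.OC(=O)[C@@H](Cc1ccc(OCc2ccccc2)c(OC)c1)[C@H](Cc1ccc(OCc2ccccc2)c(OC)c1)C(=O)O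
F11 | step 2 | (2R,3R)-2,3-bis[4-(benzyloxy)-3-methoxybenzyl]butanedioic acid | OC(=O)[C@H](Cc1ccc(OCc2ccccc2)c(OC)c1)[C@@H](Cc1ccc(OCc2ccccc2)c(OC)c1)C(=O)O
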